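**Assumption (one line):** the lactamide-directed dearomatization (step 6) is assumed to proceed through the six-membered transition state with the lactamide methyl pseudo-equatorial; the lactamide enantiomer used in step 3 is the one that gives the 8aR lactone.

## Retrosynthetic overview

1. 13 ⇐ 12: hydrolysis of a γ,δ-epoxy enone at the allylic carbon (inversion at C4, C5–O retained).
2. 12 ⇐ 11: Luche reduction / Stork–Danheiser 1,3-carbonyl transposition of an epoxy vinylogous ester; this moves C=O next to C6 and expels the lactate tether.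
3. 11 ⇐ 10: lactone opening and OH-directed nucleophilic epoxidation of a 3-alkoxy-p-quinol (sets C5).
4. 10 ⇐ 9 (key step): lactamide-tethered, diastereoselective oxidative dearomatization of a 4-alkylresorcinol (sets C6); 9 ⇐ oleic acid redox-active ester + bromoresorcinol ether by Ni decarboxylative sp3–sp2 coupling, which delivers the whole (Z)-C17 chain.
5. Ring order: the carbocycle is the purchased arene (no carbocyclisation). Only a temporary 1,4-dioxanone (step 6) and an epoxide (step 7) are formed, and both are opened again.

## Route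

**Step 1**
Reactants: 1 oleic acid; 2 N-hydroxyphthalimide
Product: 3 N-(oleoyloxy)phthalimide (redox-active ester)
Conditions: DIC, DMAP (cat.), CH2Cl2, rt
Reagents that add atoms: none (both partners are numbered reactants)
Why: Steglich-type esterification; activates the acid for decarboxylative coupling without touching the Z-alkene.

**Step 2**
Reactants: 4 4-bromoresorcinol
Product: 5 2-bromo-5-(tert-butyldimethylsilyloxy)phenol
Conditions: TBSCl (1.05 equiv), imidazole, CH2Cl2/DMF, –20 → 0 °C
Reagents that add atoms: TBSCl, CC(C)(C)[Si](C)(C)Cl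
Why: Regioselective silylation of the unhindered OH para to Br; the OH ortho to Br is hindered and H-bonded to Br. Minor regioisomer removed by chromatography.

**Step 3**
Reactants: 5; 6 N,N-dimethyllactamide (enantiomer chosen for the required 8aR configuration in step 6)
Product: 7 2-[2-bromo-5-(TBSO)phenoxy]-N,N-dimethylpropanamide
Conditions: PPh3, DIAD, THF, 0 °C → rt
Reagents that add atoms: none
Why: Mitsunobu etherification; clean SN2 inversion at the lactate carbon converts the lactamide into the aryloxy tether.

**Step 4**
Reactants: 7; 3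
Product: 8 2-[5-(TBSO)-2-((Z)-heptadec-8-enyl)phenoxy]-N,N-dimethylpropanamide
Conditions: NiBr2·dme (10 mol %), dtbbpy (10 mol %), Zn, NaI, DMA, 30–40 °C, slow addition of 3
Reagents that add atoms: none
Why: Ni-catalysed decarboxylative cross-electrophile coupling (Weix type). The primary C17 radical formed by loss of CO2 and phthalimide is captured by the aryl–Ni species; the remote Z-alkene, amide and silyl ether are inert.

**Step 5**
Reactants: 8
Product: 9 2-[2-((Z)-heptadec-8-enyl)-5-hydroxyphenoxy]-N,N-dimethylpropanamide
Conditions: TBAF, AcOH, THF, 0 °C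
Reagents that add atoms: none
Why: Fluoride desilylation, buffered so the α-aryloxy amide stereocentre is not epimerised.

**Step 6 (key step)**
Reactants: 9
Product: 10 (8aR)-8a-[(Z)-heptadec-8-enyl]-3-methyl-3H-1,4-benzodioxine-2,6(8aH)-dione (cyclohexa-2,5-dienone fused to a 1,4-dioxan-2-one)
Conditions: PhI(OCOCF3)2 (1.1 equiv), CH2Cl2, –40 → 0 °C; then H2O/NaHCO3
Reagents that add atoms: water, O (lactone C=O oxygen, from hydrolysis of the iminium ether; Me2NH is lost)
Why: Tethered oxidative dearomatization of a resorcinol (Pettus type). The amide oxygen traps the phenoxonium ion at the alkyl-bearing para carbon through a six-membered transition state. The methyl sits pseudo-equatorial because the pseudo-axial position clashes with the C17 chain, and the chosen lactamide enantiomer fixes the quaternary C–O centre as 8aR (C6 of the target). The minor diastereomer is removed by chromatography, so the ee is that of the lactamide.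

**Step 7**
Reactants: 10
Product: 11 2-{[(1S,5R,6R)-5-[(Z)-heptadec-8-enyl]-5-hydroxy-2-oxo-7-oxabicyclo[4.1.0]hept-3-en-4-yl]oxy}propanoic acid (epoxide cis to the tertiary OH)
Conditions: LiOH, THF/H2O, 0 °C; then 30% H2O2, 0 °C; Na2SO3; pH 4
Reagents that add atoms: hydrogen peroxide, OO (epoxide O); water/hydroxide, O (carboxylic acid OH)
Why: Saponification frees the tertiary OH, followed by hydroxyl-directed Weitz–Scheffer epoxidation. Hydroperoxide attacks only the unsubstituted enone (the other is a deactivated vinylogous ester) and is delivered by H-bonding syn to the γ-OH, setting C5–O cis to C6–OH. The chain alkene is inert to a nucleophilic oxidant.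

**Step 8**
Reactants: 11
Product: 12 (4R,5R,6R)-4,5-epoxy-6-[(Z)-heptadec-8-enyl]-6-hydroxycyclohex-2-en-1-one
Conditions: NaBH4, CeCl3·7H2O, MeOH, –40 → –10 °C; then 10% aq. oxalic acid, THF, rt
Reagents that add atoms: water, O (new C1 carbonyl oxygen)
Why: Luche 1,2-reduction followed by Stork–Danheiser transposition. Acid hydrolysis of the γ-hydroxy enol ether expels lactic acid and water, placing the carbonyl next to C6 and the alkene at C2=C3. No stereocentre of 12 is touched, and the new carbinol centre is destroyed.

**Step 9**
Reactants: 12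
Product: 13 pleiogenone A, (4S,5R,6R)-4,5,6-trihydroxy-6-[(Z)-heptadec-8-enyl]cyclohex-2-en-1-one
Conditions: 0.2 M HClO4, THF/H2O (3:1), 0 °C → rt
Reagents that add atoms: water, O (C4–OH)
Why: Acid-catalysed hydrolysis of a vinyl epoxide. Water attacks the allylic C4 (C5 is neopentyl-like, next to the quaternary carbon) with inversion, giving the 4,5-trans diol while C5–O stays cis to C6–OH. A non-nucleophilic acid avoids halohydrin formation.

## Compound list

1 | oleic acid, (9Z)-octadec-9-enoic acid | CCCCCCCC/C=C\CCCCCCCC(=O)O | starting material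
2 | N-hydroxyphthalimide | ON1C(=O)c2ccccc2C1=O | starting material
3 | 1,3-dioxoisoindolin-2-yl (9Z)-octadec-9-enoate | CCCCCCCC/C=C\CCCCCCCC(=O)ON1C(=O)c2ccccc2C1=O | intermediate
4 | 4-bromoresorcinol | Oc1ccc(Br)c(O)c1 | starting material
5 | 2-bromo-5-(tert-butyldimethylsilyloxy)phenol | Oc1cc(O[Si](C)(C)C(C)(C)C)ccc1Br | intermediate
6 | 2-hydroxy-N,N-dimethylpropanamide (one enantiomer; lactate stereocentre left unspecified in the SMILES of 6–11) | CC(O)C(=O)N(C)C | starting material
7 | 2-[2-bromo-5-(TBSO)phenoxy]-N,N-dimethylpropanamide | CC(Oc1cc(O[Si](C)(C)C(C)(C)C)ccc1Br)C(=O)N(C)C | intermediate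
8 | 2-[5-(TBSO)-2-((Z)-heptadec-8-enyl)phenoxy]-N,N-dimethylpropanamide | CC(Oc1cc(O[Si](C)(C)C(C)(C)C)ccc1CCCCCCC/C=C\CCCCCCCC)C(=O)N(C)C | intermediate
9 | 2-[2-((Z)-heptadec-8-enyl)-5-hydroxyphenoxy]-N,N-dimethylpropanamide | CC(Oc1cc(O)ccc1CCCCCCC/C=C\CCCCCCCC)C(=O)N(C)C | intermediate
10 | (8aR)-8a-[(Z)-heptadec-8-enyl]-3-methyl-3H-1,4-benzodioxine-2,6(8aH)-dione | CCCCCCCC/C=C\CCCCCCC[C@@]12C=CC(=O)C=C1OC(C)C(=O)O2 | intermediate
11 | 2-{[(1S,5R,6R)-5-[(Z)-heptadec-8-enyl]-5-hydroxy-2-oxo-7-oxabicyclo[4.1.0]hept-3-en-4-yl]oxy}propanoic acid | CCCCCCCC/C=C\CCCCCCC[C@]1(O)C(OC(C)C(O)=O)=CC(=O)[C@H]2O[C@@H]12 | intermediate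
12 | (4R,5R,6R)-4,5-epoxy-6-[(Z)-heptadec-8-enyl]-6-hydroxycyclohex-2-en-1-one | CCCCCCCC/C=C\CCCCCCC[C@]1(O)C(=O)C=C[C@H]2O[C@@H]12 | intermediate
13 | pleiogenone A, (4S,5R,6R)-4,5,6-trihydroxy-6-[(Z)-heptadec-8-enyl]cyclohex-2-en-1-one | CCCCCCCC/C=C\CCCCCCC[C@]1(O)C(=O)C=C[C@H](O)[C@H]1O | target

## Summary

**Total steps:** 9.
**Longest linear sequence:** 8 (4 → 5 → 7 → 8 → 9 → 10 → 11 → 12 → 13; step 1 is the convergent branch).

**Three steps most likely to fail, with fallbacks:**

1. **Step 6** (diastereoselectivity and chemoselectivity of the dearomatization). Fallback: switch from auxiliary control to reagent control. Use an achiral glycolic acid tether and a preformed chiral C2-symmetric aryl-λ3-iodane (Kita–Ishihara-type enantioselective oxidative lactonization) to form the same dioxanone.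

2. **Step 7** (facial and regioselectivity of the epoxidation). Fallback: replace the epoxide logic with a tether. Boronate-tethered oxa-Michael addition from the C6–OH (PhB(OH)2) forces the C5–O cis. Then hydroxylate the α′-enolate of the vinylogous ester at C4 with a Davis oxaziridine, anti to C5–O. The same Luche/acid transposition then gives 13 directly.

3. **Step 4** (cross-electrophile coupling of a hindered, electron-rich aryl bromide). Fallback: reverse the aryl polarity and the order. Couple 3 with the arylzinc from 1-bromo-2,4-bis(methoxymethoxy)benzene (Ni- or Fe-catalysed decarboxylative Negishi), then unmask, silylate the unhindered para OH and install the lactamide by Mitsunobu.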